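**Remark:** the SMILES is read as epigallocatechin-(4β→8)-catechin: upper unit 2R,3R,4R (2,3-cis, 3,4-trans), lower unit 2R,3S. The five starting materials are taken to be purchasable.

## Retrosynthetic overview

- The target comes from its deca-O-benzyl ether by hydrogenolysis.
- C4 of the upper unit is a diarylmethine carbon held between two phloroglucinol-type rings (ring A through C4a, ring D through C8), and its cation is stabilised by O1, 5-O and 7-O. It is therefore taken back to an acetal carbon that is arylated twice in one flask: first by ring A (C4–C4a, closing the upper pyran ring C), then by C8 of tetra-O-benzylcatechin (C4–C8).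
- In the open-chain precursor ring A is a 3,5-bis(benzyloxy)phenyl ether whose two ortho carbons are equivalent, so the ring closure has a single outcome. This ether comes from a β-hydroxy acetal and an aryl bromide by aryl–O coupling.
- The β-hydroxy acetal comes from an Evans syn-glycolate aldol reaction, which sets C2 and C3 of the upper unit, followed by change of the carbonyl group into a dimethyl acetal.
- Ring order: rings A, B, D, E and the lower pyran ring F are bought (aryl bromide, aldehyde, (+)-catechin). The only ring made is the upper pyran ring C, in the key step.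

Key step: step 8

## Route

Step 1
Reactants: 1 (S)-4-benzyl-1,3-oxazolidin-2-one; 2 benzyloxyacetyl chloride
Product: 3 (S)-4-benzyl-3-[(benzyloxy)acetyl]-1,3-oxazolidin-2-one
Conditions: Et3N, DMAP (cat.), CH2Cl2, 0 °C → rt
Reagents that add atoms: none
Why: N-acylation of the oxazolidinone by the acid chloride under nucleophilic catalysis should give the glycolyl imide without touching the stereocentre.

Step 2
Reactants: 3 (S)-4-benzyl-3-[(benzyloxy)acetyl]-1,3-oxazolidin-2-one; 4 3,4,5-tris(benzyloxy)benzaldehyde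
Product: 6 (S)-4-benzyl-3-[(2S,3R)-2-(benzyloxy)-3-hydroxy-3-[3,4,5-tris(benzyloxy)phenyl]propanoyl]-1,3-oxazolidin-2-one, via Z-dibutylboron enolate 5 (not isolated)
Conditions: Bu2BOTf, Et3N, CH2Cl2, −78 → 0 °C; then 4, −78 → 0 °C; then H2O2, MeOH, pH 7 buffer, 0 °C
Reagents that add atoms: none
Why: Evans syn-aldol reaction, in which the Z-boron enolate adds to the aldehyde through a Zimmerman–Traxler chair on the enolate face turned away from the benzyl group of the auxiliary, which should set both new stereocentres (2S,3R, syn), the later C3 and C2 of the upper flavan unit.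

Step 3
Reactants: 6 Evans syn-aldol adduct
Product: 7 (2S,3R)-2-(benzyloxy)-3-hydroxy-N-methoxy-N-methyl-3-[3,4,5-tris(benzyloxy)phenyl]propanamide
Conditions: MeNHOMe·HCl, AlMe3, THF, −10 → 0 °C; aq. Rochelle salt
Reagents that add atoms: N,O-dimethylhydroxylamine hydrochloride, CNOC.Cl
Why: Weinreb transamination of the imide by the aluminium amide, assisted by the free β-hydroxyl group, should remove the auxiliary without retro-aldol cleavage or epimerisation.

Step 4
Reactants: 7 Weinreb amide
Product: 8 (2S,3R)-2-(benzyloxy)-3-hydroxy-3-[3,4,5-tris(benzyloxy)phenyl]propanal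
Conditions: DIBAL-H, THF, −78 °C; aq. Rochelle salt
Reagents that add atoms: none
Why: Hydride reduction of a Weinreb amide should stop at the aldehyde because the chelated tetrahedral intermediate lasts until work-up, and at −78 °C neither stereocentre is touched.

Step 5
Reactants: 8 β-hydroxy aldehyde (used crude)
Product: 9 (1R,2S)-2-(benzyloxy)-3,3-dimethoxy-1-[3,4,5-tris(benzyloxy)phenyl]propan-1-ol
Conditions: HC(OMe)3, PPTS (cat.), MeOH, rt
Reagents that add atoms: trimethyl orthoformate, COC(OC)OC; methanol, CO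
Why: Acid-catalysed acetalisation with the orthoformate as water scavenger should mask the aldehyde as a base-stable dimethyl acetal that keeps the later C4 at the oxidation level needed in the key step.

Step 6
Reactants: 9 β-hydroxy acetal; 10 1,3-bis(benzyloxy)-5-bromobenzene
Product: 11 1,3-bis(benzyloxy)-5-{(1R,2S)-2-(benzyloxy)-3,3-dimethoxy-1-[3,4,5-tris(benzyloxy)phenyl]propoxy}benzene
Conditions: RockPhos Pd G3 (cat.), Cs2CO3, toluene, 90 °C
Reagents that add atoms: none
Why: Palladium-catalysed C–O cross-coupling (Buchwald–Hartwig etherification) of the secondary alcohol forms the aryl–oxygen bond, so the C–O bond at the carbinol carbon is never broken and its configuration (the later C2) should be retained.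

Step 7
Reactants: 12 (+)-catechin
Product: 13 5,7,3',4'-tetra-O-benzyl-(+)-catechin
Conditions: BnBr, K2CO3, DMF, 0 °C → rt
Reagents that add atoms: benzyl bromide, BrCc1ccccc1
Why: Williamson ether synthesis with a weak base should alkylate only the four phenols and leave the secondary 3-OH and both stereocentres untouched.

Step 8
Reactants: 11 open-chain aryl ether acetal; 13 5,7,3',4'-tetra-O-benzyl-(+)-catechin (3 equiv, excess recovered)
Product: 15 3,5,7,3',4',5'-hexa-O-benzylepigallocatechin-(4β→8)-5,7,3',4'-tetra-O-benzylcatechin, via 4-methoxyflavan 14 (not isolated)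
Conditions: TMSOTf (0.3 equiv), 4 Å MS, CH2Cl2, −78 → −30 °C; then Et3N
Reagents that add atoms: none
Why: Proposed new method: TMSOTf ionises the dimethyl acetal of 11 to an oxocarbenium ion at the later C4, an ortho carbon of the 3,5-bis(benzyloxy)phenyl ether attacks it to give 4-methoxyflavan 14, and 14 ionises again to a C4 cation stabilised by O1 and the 5- and 7-benzyloxy groups, to which C8 of 13 adds. The closest known reaction types are the Lewis-acid cyclisation of aryloxy acetals to 4-alkoxychromans and the TMSOTf-mediated Friedel–Crafts coupling of 4-alkoxyflavan-3-ol derivatives with protected flavan-3-ols, which are merged here on an open-chain precursor. The upper pyran ring is closed by a 6-exo-trig Friedel–Crafts attack on the exocyclic C=O+ bond, and since both ortho carbons of ring A are equivalent only one ring can result. The only new stereocentre, C4, is set in the second arylation: the 3-benzyloxy group on the α face of the half-chair cation (cis to the 2-aryl group) shields that face, so C8 should enter from the β face and give the 3,4-trans (4β) product whatever the configuration of C4 in 14. Ring closure has to precede intermolecular capture of the first oxocarbenium ion and attack by ring B, which the six-membered transition state and the threefold oxygen activation of the ring A carbon should secure (ring B could only close a five-membered ring). C8 of 13 has to win over C6 and over the rings of the product, which rests on the higher nucleophilicity of C8 in 5,7-di-O-benzylflavan-3-ols and on the excess of 13.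

Step 9
Reactants: 15 deca-O-benzyl dimer
Product: 16 epigallocatechin-(4β→8)-catechin
Conditions: H2 (1 atm), Pd(OH)2/C, THF/MeOH/H2O, rt
Reagents that add atoms: none
Why: Hydrogenolysis of the ten benzyl ethers over Pearlman's catalyst under neutral conditions should free all hydroxyl groups without cleaving the C2–O1 bonds or the interflavan bond and without touching a stereocentre.

## Compound list

1 | (S)-4-benzyl-1,3-oxazolidin-2-one | O=C1N[C@@H](Cc2ccccc2)CO1 | starting material
2 | benzyloxyacetyl chloride | ClC(=O)COCc1ccccc1 | starting material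
3 | (S)-4-benzyl-3-[(benzyloxy)acetyl]-1,3-oxazolidin-2-one | O=C(COCc1ccccc1)N1[C@@H](Cc2ccccc2)COC1=O | intermediate
4 | 3,4,5-tris(benzyloxy)benzaldehyde | O=Cc1cc(OCc2ccccc2)c(OCc2ccccc2)c(OCc2ccccc2)c1 | starting material
5 | Z-dibutylboron enolate of 3 | CCCCB(CCCC)O/C(=C\OCc1ccccc1)N1[C@@H](Cc2ccccc2)COC1=O | intermediate (not isolated)
6 | (S)-4-benzyl-3-[(2S,3R)-2-(benzyloxy)-3-hydroxy-3-[3,4,5-tris(benzyloxy)phenyl]propanoyl]-1,3-oxazolidin-2-one | O[C@H](c1cc(OCc2ccccc2)c(OCc2ccccc2)c(OCc2ccccc2)c1)[C@H](OCc1ccccc1)C(=O)N1[C@@H](Cc2ccccc2)COC1=O | intermediate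
7 | (2S,3R)-2-(benzyloxy)-3-hydroxy-N-methoxy-N-methyl-3-[3,4,5-tris(benzyloxy)phenyl]propanamide | O[C@H](c1cc(OCc2ccccc2)c(OCc2ccccc2)c(OCc2ccccc2)c1)[C@H](OCc1ccccc1)C(=O)N(C)OC | intermediate
8 | (2S,3R)-2-(benzyloxy)-3-hydroxy-3-[3,4,5-tris(benzyloxy)phenyl]propanal | O[C@H](c1cc(OCc2ccccc2)c(OCc2ccccc2)c(OCc2ccccc2)c1)[C@H](OCc1ccccc1)C=O | intermediate
9 | (1R,2S)-2-(benzyloxy)-3,3-dimethoxy-1-[3,4,5-tris(benzyloxy)phenyl]propan-1-ol | O[C@H](c1cc(OCc2ccccc2)c(OCc2ccccc2)c(OCc2ccccc2)c1)[C@H](OCc1ccccc1)C(OC)OC | intermediate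
10 | 1,3-bis(benzyloxy)-5-bromobenzene | Brc1cc(OCc2ccccc2)cc(OCc2ccccc2)c1 | starting material
11 | 1,3-bis(benzyloxy)-5-{(1R,2S)-2-(benzyloxy)-3,3-dimethoxy-1-[3,4,5-tris(benzyloxy)phenyl]propoxy}benzene | c1c(OCc3ccccc3)cc(OCc3ccccc3)cc1O[C@H](c1cc(OCc3ccccc3)c(OCc3ccccc3)c(OCc3ccccc3)c1)[C@H](OCc3ccccc3)C(OC)OC | intermediate
12 | (+)-catechin, (2R,3S) | Oc1cc(O)c2c(c1)O[C@H](c1ccc(O)c(O)c1)[C@@H](O)C2 | starting material
13 | 5,7,3',4'-tetra-O-benzyl-(+)-catechin | O(Cc3ccccc3)c1cc(OCc3ccccc3)c2c(c1)O[C@H](c1ccc(OCc3ccccc3)c(OCc3ccccc3)c1)[C@@H](O)C2 | intermediate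
14 | 4-methoxy-3,5,7,3',4',5'-hexa-O-benzylepigallocatechin (2,3-cis, both C4 epimers) | O(Cc3ccccc3)c1cc(OCc3ccccc3)c2c(c1)O[C@H](c1cc(OCc3ccccc3)c(OCc3ccccc3)c(OCc3ccccc3)c1)[C@H](OCc3ccccc3)C2OC | intermediate (not isolated)
15 | 3,5,7,3',4',5'-hexa-O-benzylepigallocatechin-(4β→8)-5,7,3',4'-tetra-O-benzylcatechin | O(Cc3ccccc3)c1cc(OCc3ccccc3)c2c(c1)O[C@H](c1cc(OCc3ccccc3)c(OCc3ccccc3)c(OCc3ccccc3)c1)[C@H](OCc3ccccc3)[C@H]2c1c(OCc3ccccc3)cc(OCc3ccccc3)c2c1O[C@H](c1ccc(OCc3ccccc3)c(OCc3ccccc3)c1)[C@@H](O)C2 | intermediate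
16 | epigallocatechin-(4β→8)-catechin | Oc1cc(O)c2c(c1)O[C@H](c1cc(O)c(O)c(O)c1)[C@H](O)[C@H]2c1c(O)cc(O)c2c1O[C@H](c1ccc(O)c(O)c1)[C@@H](O)C2 | target

## Step count and risks

Total step count: 9. Longest linear sequence: 8 (steps 1–6, 8 and 9); step 7 is the side branch.

**Step 8 (Proposed new method).** Three processes may go wrong:
- capture of the first oxocarbenium ion by 13 before ring closure, which would leave C4 to be set in an uncontrolled cyclisation;
- ionisation of the benzylic C–O bond of the aryl ether, with loss of ring A;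
- attack of the product on further cation, leading to oligomers.

The fallback separates ring construction from coupling and takes the upper unit from the chiral pool. It sets out from 13, which stays the nucleophile. (−)-Epigallocatechin F1 (purchased) would be benzylated on its five phenols (BnBr, K2CO3, DMF) to 5,7,3',4',5'-penta-O-benzylepigallocatechin F2. The 3-OH would then be benzylated (NaH, BnBr, DMF, 0 °C) to the hexa-O-benzyl ether F3. Oxidation of C4 with DDQ in the presence of 2-ethoxyethanol (CH2Cl2, rt) should give the 4β-(2-ethoxyethoxy) derivative F4. TMSOTf-mediated Friedel–Crafts coupling of F4 with an excess of 13 (CH2Cl2, −78 °C) comes back to the route at 15.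

**Step 6.** The hindered palladium alkoxide may undergo β-hydride elimination (oxidation of the carbinol, reduction of the aryl bromide) faster than C–O reductive elimination, or may not form at all. The fallback makes the ether by substitution with inversion and sets out from 9. Dess–Martin oxidation (NaHCO3, CH2Cl2) would give (R)-2-(benzyloxy)-3,3-dimethoxy-1-[3,4,5-tris(benzyloxy)phenyl]propan-1-one F5. Chelation-controlled reduction (Zn(BH4)2, Et2O, −20 °C) should give the anti alcohol (1S,2S)-2-(benzyloxy)-3,3-dimethoxy-1-[3,4,5-tris(benzyloxy)phenyl]propan-1-ol F6. Mitsunobu etherification of F6 with 3,5-bis(benzyloxy)phenol F7 (purchased; PPh3, DIAD, toluene, 0 °C) inverts the carbinol carbon and comes back to the route at 11.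

**Step 4.** The unprotected β-hydroxy aldehyde may suffer over-reduction, retro-aldol cleavage or epimerisation at the α-carbon during work-up and the following acetalisation. The fallback protects the hydroxyl group first and sets out from 7. Silylation (TESCl, imidazole, DMF) would give (2S,3R)-2-(benzyloxy)-N-methoxy-N-methyl-3-(triethylsilyloxy)-3-[3,4,5-tris(benzyloxy)phenyl]propanamide F8. DIBAL-H reduction (THF, −78 °C) would give (2S,3R)-2-(benzyloxy)-3-(triethylsilyloxy)-3-[3,4,5-tris(benzyloxy)phenyl]propanal F9. Acetalisation with HC(OMe)3 and CSA in MeOH, which also removes the silyl ether, comes back to the route at 9.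

## Further compounds

F1 | step 8 | (−)-epigallocatechin (purchased) | Oc1cc(O)c2c(c1)O[C@H](c1cc(O)c(O)c(O)c1)[C@H](O)C2
F2 | step 8 | 5,7,3',4',5'-penta-O-benzyl-(−)-epigallocatechin | O(Cc3ccccc3)c1cc(OCc3ccccc3)c2c(c1)O[C@H](c1cc(OCc3ccccc3)c(OCc3ccccc3)c(OCc3ccccc3)c1)[C@H](O)C2
F3 | step 8 | 3,5,7,3',4',5'-hexa-O-benzyl-(−)-epigallocatechin | O(Cc3ccccc3)c1cc(OCc3ccccc3)c2c(c1)O[C@H](c1cc(OCc3ccccc3)c(OCc3ccccc3)c(OCc3ccccc3)c1)[C@H](OCc3ccccc3)C2
F4 | step 8 | 4β-(2-ethoxyethoxy)-3,5,7,3',4',5'-hexa-O-benzylepigallocatechin | O(Cc3ccccc3)c1cc(OCc3ccccc3)c2c(c1)O[C@H](c1cc(OCc3ccccc3)c(OCc3ccccc3)c(OCc3ccccc3)c1)[C@H](OCc3ccccc3)[C@H]2OCCOCC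
F5 | step 6 | (R)-2-(benzyloxy)-3,3-dimethoxy-1-[3,4,5-tris(benzyloxy)phenyl]propan-1-one | O=C(c1cc(OCc2ccccc2)c(OCc2ccccc2)c(OCc2ccccc2)c1)[C@H](OCc1ccccc1)C(OC)OC
F6 | step 6 | (1S,2S)-2-(benzyloxy)-3,3-dimethoxy-1-[3,4,5-tris(benzyloxy)phenyl]propan-1-ol | O[C@@H](c1cc(OCc2ccccc2)c(OCc2ccccc2)c(OCc2ccccc2)c1)[C@H](OCc1ccccc1)C(OC)OC
F7 | step 6 | 3,5-bis(benzyloxy)phenol (purchased) | Oc1cc(OCc2ccccc2)cc(OCc2ccccc2)c1
F8 | step 4 | (2S,3R)-2-(benzyloxy)-N-methoxy-N-methyl-3-(triethylsilyloxy)-3-[3,4,5-tris(benzyloxy)phenyl]propanamide | CC[Si](CC)(CC)O[C@H](c1cc(OCc2ccccc2)c(OCc2ccccc2)c(OCc2ccccc2)c1)[C@H](OCc1ccccc1)C(=O)N(C)OC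
F9 | step 4 | (2S,3R)-2-(benzyloxy)-3-(triethylsilyloxy)-3-[3,4,5-tris(benzyloxy)phenyl]propanal | CC[Si](CC)(CC)O[C@H](c1cc(OCc2ccccc2)c(OCc2ccccc2)c(OCc2ccccc2)c1)[C@H](OCc1ccccc1)C=O
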